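**Plan**
- Retrosynthesis: cut O1–C2 of pyranone ring C, which gives the (αR,βS)-epoxide of a 2',6'-dihydroxychalcone. Then cut the oxirane oxygen (E-chalcone), then Cα=Cβ (acetophenone + vanillin), then the 7-O–prenyl bond (phloroacetophenone + prenol).
- Forward: rings A and B are bought. The prenyl ether is set first, the C3 chain is joined by Claisen–Schmidt condensation, and the enone is epoxidised. Ring C, the only ring made, closes in the last step.
- Enabling feature: C2 is benzylic to ring B and para to its 4'-OH, so an oxirane spanning C2–C3 opens at C2 (p-quinone-methide-like) and leaves its oxygen behind as 3-OH. Ring A carries two equivalent OH groups ortho to the C4 carbonyl; either one closes the same ring and the other becomes 5-OH.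
- Stereochemistry: one catalytic Juliá–Colonna epoxidation sets both centres. C3 keeps the Cα–O bond, and C2 arises by inversion at Cβ, backed by the trans preference of ring C.
- Helpers: three MOM groups keep the enone electrophilic and block early cyclisation, and they leave in the key step itself. That step mirrors the biosynthetic chalcone-to-flavanoid closure one oxidation level higher. The nucleophilic oxidant spares the prenyl alkene.

Key step: step 6

Remark on the chemistry: the descriptors of the SMILES correspond to (2R,3R), the 2,3-trans dihydroflavonol. Flavonoid numbering is used (rings A, B, C; O1, C2, C3, C4), and α/β denote the chalcone carbons that become C3/C2.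

**Step 1**
Reactants: 1 2,4,6-trihydroxyacetophenone (dried); 2 3-methylbut-2-en-1-ol (prenol)
Product: 3 1-[2,6-dihydroxy-4-(3-methylbut-2-enyloxy)phenyl]ethanone
Conditions: PPh3, DIAD, THF, 0 °C → rt
Reagents that add atoms: none
Why: Mitsunobu etherification should take place at the 4-OH, which is the most acidic phenol (para to the acetyl group) and the only one neither hydrogen-bonded to nor flanked by the carbonyl, and O-phosphonium activation of the primary allylic alcohol favours O- over C-alkylation of the phloroglucinol ring; no stereocentre is formed.

**Step 2**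
Reactants: 3 1-[2,6-dihydroxy-4-(3-methylbut-2-enyloxy)phenyl]ethanone
Product: 4 1-[2,6-bis(methoxymethoxy)-4-(3-methylbut-2-enyloxy)phenyl]ethanone
Conditions: NaH, MOMCl, DMF, 0 °C → rt
Reagents that add atoms: chloromethyl methyl ether (MOMCl), COCCl
Why: Williamson-type O-alkylation of the bis-phenoxide with MOMCl masks both ortho phenols, so that the later enone stays electrophilic and cannot cyclise early, and the prenyl ether and the ketone are inert to these conditions.

**Step 3**
Reactants: 5 vanillin (4-hydroxy-3-methoxybenzaldehyde)
Product: 6 3-methoxy-4-(methoxymethoxy)benzaldehyde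
Conditions: MOMCl, K2CO3, acetone, rt
Reagents that add atoms: chloromethyl methyl ether (MOMCl), COCCl
Why: Phenol O-alkylation with MOMCl removes the acidic 4-OH, which as its phenoxide would deactivate the aldehyde in the aldol step and the enone in the epoxidation.

**Step 4**
Reactants: 4 1-[2,6-bis(methoxymethoxy)-4-(3-methylbut-2-enyloxy)phenyl]ethanone; 6 3-methoxy-4-(methoxymethoxy)benzaldehyde
Product: 7 (E)-1-[2,6-bis(methoxymethoxy)-4-(3-methylbut-2-enyloxy)phenyl]-3-[3-methoxy-4-(methoxymethoxy)phenyl]prop-2-en-1-one
Conditions: KOH, EtOH–H2O, rt
Reagents that add atoms: none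
Why: Claisen–Schmidt condensation of a methyl ketone with a non-enolisable aldehyde, followed by E1cB dehydration, should give the thermodynamically favoured E-enone, and MOM and prenyl ethers are stable to hydroxide.

**Step 5**
Reactants: 7 (E)-chalcone
Product: 8 [(2R,3S)-3-[3-methoxy-4-(methoxymethoxy)phenyl]oxiran-2-yl][2,6-bis(methoxymethoxy)-4-(3-methylbut-2-enyloxy)phenyl]methanone, the (αR,βS)-trans-epoxide
Conditions: poly-L-leucine (cat.), urea–H2O2, DBU, THF, rt; polymer filtered off; Et3N-deactivated silica
Reagents that add atoms: hydrogen peroxide (as urea adduct), OO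
Why: Juliá–Colonna epoxidation (asymmetric Weitz–Scheffer reaction): hydroperoxide adds only to the electron-poor enone and leaves the electron-rich prenyl alkene alone, the E geometry is carried into the trans-oxirane, and the N-terminal turns of α-helical poly-L-leucine bind the peroxy-enolate so that oxygen reaches the face giving the (αR,βS)-epoxide, the usual sense for chalcones with the L-polymer.

**Step 6**
Reactants: 8 (αR,βS)-trans-epoxide
Product: 10 (2R,3R)-3,5-dihydroxy-2-(4-hydroxy-3-methoxyphenyl)-7-(3-methylbut-2-enyloxy)-2,3-dihydrochromen-4-one (target), via triphenolic epoxide 9 (not isolated)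
Conditions: dilute HCl (ca. 0.2 M), MeOH–THF, 40 °C, Ar, stopped once the last MOM group is gone; NaHCO3 quench
Reagents that add atoms: none
Why: Acid methanolysis removes the three MOM acetals to give triphenolic epoxide 9, whose protonated oxirane stretches its Cβ–O bond (benzylic and para to the freed 4-OH of ring B, hence p-quinone-methide-like) until one ortho-OH of ring A captures Cβ, which forms the O1–C2 bond and leaves the former oxirane oxygen as 3-OH. The closest known reaction type is the acid-induced deprotection–cyclisation of 2'-O-MOM chalcone epoxides to dihydroflavonols, that is the Algar–Flynn–Oyamada manifold stopped at the dihydroflavonol stage. Ring C closes in the 6-endo-tet mode (6-endo-trig if a free quinone methide intervenes). C3 keeps the untouched Cα–O bond of the epoxide (R) and C2 becomes R by backside attack on the βS carbon; should methanol or full ionisation reach Cβ first, the adduct re-ionises and the C3 carbinol steers the aryl group into the equatorial 2,3-trans position, which reversible ring opening through the 4'-OH also favours thermodynamically, so all channels should converge on (2R,3R). The step needs 6-endo attack over 5-exo attack (aurone series) and over 1,2-aroyl shift (isoflavone series), secured by the guaiacyl donor at Cβ, the destabilising acyl group at Cα and the nucleophilic solvent, and it needs MOM loss without ionisation or solvent addition at the prenyl ether, secured by the much faster oxocarbenium pathway of aryl formaldehyde acetals in dilute acid. No choice between the two ring A hydroxyls is needed, because rotation about the aryl–carbonyl bond interchanges them, and the one left over becomes the chelated 5-OH.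

**Compound list**
1 | 2,4,6-trihydroxyacetophenone | CC(=O)c1c(O)cc(O)cc1O | starting material
2 | 3-methylbut-2-en-1-ol (prenol) | CC(C)=CCO | starting material
3 | 1-[2,6-dihydroxy-4-(3-methylbut-2-enyloxy)phenyl]ethanone | CC(=O)c1c(O)cc(OCC=C(C)C)cc1O | intermediate
4 | 1-[2,6-bis(methoxymethoxy)-4-(3-methylbut-2-enyloxy)phenyl]ethanone | CC(=O)c1c(OCOC)cc(OCC=C(C)C)cc1OCOC | intermediate
5 | vanillin | COc1cc(C=O)ccc1O | starting material
6 | 3-methoxy-4-(methoxymethoxy)benzaldehyde | COCOc1ccc(C=O)cc1OC | intermediate
7 | (E)-chalcone, tris-MOM, 4'-O-prenyl | COCOc1ccc(/C=C/C(=O)c2c(OCOC)cc(OCC=C(C)C)cc2OCOC)cc1OC | intermediate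
8 | (αR,βS)-trans-chalcone epoxide, tris-MOM | O=C(c1c(OCOC)cc(OCC=C(C)C)cc1OCOC)[C@@H]2O[C@H]2c3ccc(OCOC)c(OC)c3 | intermediate
9 | [(2R,3S)-3-(4-hydroxy-3-methoxyphenyl)oxiran-2-yl][2,6-dihydroxy-4-(3-methylbut-2-enyloxy)phenyl]methanone (not isolated) | O=C(c1c(O)cc(OCC=C(C)C)cc1O)[C@@H]2O[C@H]2c3ccc(O)c(OC)c3 | intermediate
10 | (2R,3R)-7-O-prenyl-3'-O-methyltaxifolin | COc1cc([C@H]2Oc3cc(OCC=C(C)C)cc(O)c3C(=O)[C@@H]2O)ccc1O | target

**Total step count:** 6. **Longest linear sequence:** 5 (steps 1, 2, 4, 5, 6).

**Steps most likely to fail**

Step 6.
- Risk: the aryl prenyl ether may ionise, or methanol may add to its alkene, during the time the slowest MOM group needs to leave.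
- Fallback (sets out from 8, returns at 10): the prenyl ether is given up as a spectator and put back after ring closure.
- Compound 8 is heated with stronger acid (p-TsOH·H2O, MeOH, reflux). All four acid-labile ethers are solvolysed and ring C closes in the same operation, to give (2R,3R)-3'-O-methyltaxifolin F1.
- The 7-OH of F1 is para to the C4 carbonyl and is by far the most acidic hydroxyl; the 5-OH is chelated, the 4'-OH is a plain guaiacol and the 3-OH is an alcohol.
- The 7-OH is then alkylated with one equivalent of prenyl bromide (K2CO3, acetone, rt, argon).

Step 5.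
- Risk: conversion may be slow and facial selectivity poor, because the 2',6'-disubstituted aroyl group is twisted out of conjugation and may fit badly into the helical binding site.
- Fallback (sets out from 7, returns at 8): asymmetric catalysis is replaced by resolution.
- Achiral Weitz–Scheffer epoxidation (30% H2O2, NaOH, MeOH–THF, 0 °C) should give the racemic trans-epoxide, that is 8 together with its mirror image, the (2S,3R)-epoxide F2.
- The two are separated by preparative HPLC on a polysaccharide chiral stationary phase with a neutral hexane/2-propanol eluent.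

Step 1.
- Risk: site selectivity may be poor (2-O- or double alkylation), and C-alkylation of the phloroglucinol nucleus may compete.
- Fallback (sets out from 1, returns at 4): the prenylation is moved behind the MOM protection by means of a temporary silyl block.
- The least hindered 4-OH is silylated (TIPSCl, imidazole, DMF, 0 °C) to the 4-O-TIPS ether F3.
- Both remaining phenols are turned into MOM ethers (NaH, MOMCl, THF–DMF, 0 °C) to give F4.
- TBAF (THF, 0 °C) frees the single phenol F5.
- F5 is alkylated with prenyl bromide (K2CO3, DMF, rt).

**Further compounds**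
F1 | step 6 | (2R,3R)-3,5,7-trihydroxy-2-(4-hydroxy-3-methoxyphenyl)-2,3-dihydrochromen-4-one (3'-O-methyltaxifolin) | COc1cc([C@H]2Oc3cc(O)cc(O)c3C(=O)[C@@H]2O)ccc1O
F2 | step 5 | (2S,3R)-trans-epoxide, mirror image of 8 | O=C(c1c(OCOC)cc(OCC=C(C)C)cc1OCOC)[C@H]2O[C@@H]2c3ccc(OCOC)c(OC)c3
F3 | step 1 | 1-[2,6-dihydroxy-4-(triisopropylsilyloxy)phenyl]ethanone | CC(=O)c1c(O)cc(O[Si](C(C)C)(C(C)C)C(C)C)cc1O
F4 | step 1 | 1-[2,6-bis(methoxymethoxy)-4-(triisopropylsilyloxy)phenyl]ethanone | CC(=O)c1c(OCOC)cc(O[Si](C(C)C)(C(C)C)C(C)C)cc1OCOC
F5 | step 1 | 1-[4-hydroxy-2,6-bis(methoxymethoxy)phenyl]ethanone | CC(=O)c1c(OCOC)cc(O)cc1OCOC
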